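**Plan**
- Cuts: the O3–acyl ester bond; the C2–CH3 and C3–O bonds (back to a cis-fused N-Boc lactam through its 2-methyl enecarbamate); the C4a–H/C8a–H pair (back to an ene-lactam whose nitrogen was a nitrile nitrogen); then C5–C6 and C7–C8 of ring B together in one [4+2] step; last C4a=C5 (olefination) and C4–C4a (conjugate addition to acrylonitrile).
- Enabling feature: in ring B the unsubstituted C6–C7 pair lies between C5 (side-chain stereocentre) and C8, and C8a carries the ring nitrogen; with that nitrogen taken back to an enol oxygen, C8=C8a(O)–C4a=C5 is an electron-rich 2-oxy-1,3-diene and C6–C7 an acrylate used as an ethylene surrogate.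
- Forward order: a ketophosphonate, acrylonitrile and the side-chain aldehyde give the acyclic diene; ring B arises first (Diels–Alder), the acrylate carbon is removed, ring A closes as a lactam from the nitrile, and methyl, hydroxyl and ester follow.
- Stereochemistry: C5' is bought ((R)-2-propyloxirane); C5 is set by an enantioselective catalyst in the key step; C4a and C8a follow in one hydrogenation anti to the C5 chain; C3 and C2 follow in one epoxidation–reductive opening on the convex face of the cis-fused bicycle.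

Key step: step 7

Remark: atom numbers are those of the decahydroquinoline (N1, C2–C4, C4a, C5–C8, C8a; primed numbers for the octyl chain); ring A is the piperidine, ring B the carbocycle.
Assumption: the (R)-configured oxazaborolidinium salt is taken to give the (5S) adduct in step 7; if the sense of induction were the opposite, the (S)-catalyst would be used with no other change.

Step 1
Reactants: 1 5-bromopent-1-ene; 2 (R)-2-propyloxirane
Product: 4 (4R)-dec-9-en-4-ol, via pent-4-enylmagnesium bromide 3 (not isolated)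
Conditions: Mg, THF, 40 °C; then 2, CuI (10 mol%), THF, −30 → 0 °C; H2O
Reagents that add atoms: none
Why: Copper-catalysed Grignard opening of a terminal epoxide takes place at the unsubstituted carbon (SN2), so the bought carbinol centre C5' is carried over unchanged.

Step 2
Reactants: 4 (4R)-dec-9-en-4-ol
Product: 5 tert-butyl[(4R)-dec-9-en-4-yloxy]dimethylsilane
Conditions: TBSCl, imidazole, DMF, rt
Reagents that add atoms: tert-butyldimethylsilyl chloride, CC(C)(C)[Si](C)(C)Cl
Why: Standard silylation of a secondary alcohol gives an ether that should survive every step up to the final acid treatment.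

Step 3
Reactants: 5 tert-butyl[(4R)-dec-9-en-4-yloxy]dimethylsilane
Product: 7 (6R)-6-(tert-butyldimethylsilyloxy)nonanal, via ozonide 6 (not isolated)
Conditions: O3, CH2Cl2, −78 °C; then PPh3, −78 °C → rt
Reagents that add atoms: ozone, [O-][O+]=O
Why: Ozonolysis with reductive work-up cleaves the terminal alkene to the aldehyde without touching the silyl ether.

Step 4
Reactants: 8 dimethyl (2-oxopropyl)phosphonate; 9 acrylonitrile
Product: 10 dimethyl (5-cyano-2-oxopentan-3-yl)phosphonate (racemic)
Conditions: DBU (10 mol%), MeCN, 0 °C → rt (8 in slight excess)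
Reagents that add atoms: none
Why: Base-catalysed Michael addition of the doubly activated CH of the β-ketophosphonate to acrylonitrile attaches C4, C3, C2 and the future ring nitrogen, and the new centre is lost in step 5.

Step 5
Reactants: 10 dimethyl (5-cyano-2-oxopentan-3-yl)phosphonate; 7 (6R)-6-(tert-butyldimethylsilyloxy)nonanal
Product: 11 (4E,10R)-4-acetyl-10-(tert-butyldimethylsilyloxy)tridec-4-enenitrile
Conditions: Ba(OH)2 (0.8 equiv), THF–H2O (40:1), rt
Reagents that add atoms: none
Why: Horner–Wadsworth–Emmons olefination of an α-substituted β-ketophosphonate should give the trisubstituted enone with the aldehyde chain trans to the acetyl group (E), the geometry that later places the side chain outside on the diene.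

Step 6
Reactants: 11 (4E,10R)-4-acetyl-10-(tert-butyldimethylsilyloxy)tridec-4-enenitrile
Product: 12 (4E,10R)-10-(tert-butyldimethylsilyloxy)-4-[1-(triisopropylsilyloxy)ethenyl]tridec-4-enenitrile
Conditions: TIPSOTf, Et3N, CH2Cl2, 0 °C
Reagents that add atoms: triisopropylsilyl trifluoromethanesulfonate, CC(C)[Si](C(C)C)(C(C)C)OS(=O)(=O)C(F)(F)F
Why: Soft enolisation of the methyl ketone gives the cross-conjugated 2-silyloxy diene because the other α-carbon is fully substituted, while nitrile and silyl ether are inert.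

Step 7
Reactants: 12 (4E,10R)-10-(tert-butyldimethylsilyloxy)-4-[1-(triisopropylsilyloxy)ethenyl]tridec-4-enenitrile; 13 2,2,2-trifluoroethyl prop-2-enoate
Product: 14 2,2,2-trifluoroethyl (1S,2S)-2-[(5R)-5-(tert-butyldimethylsilyloxy)octyl]-3-(2-cyanoethyl)-4-(triisopropylsilyloxy)cyclohex-3-ene-1-carboxylate
Conditions: (R)-oxazaborolidinium triflimide [from (R)-α,α-diphenylprolinol, o-tolylboroxine and HNTf2] (20 mol%), CH2Cl2, −78 → −20 °C
Reagents that add atoms: none
Why: The cationic oxazaborolidinium salt binds the acrylate carbonyl and lowers its LUMO, and the electron-rich 2-silyloxy diene adds in a concerted but asynchronous [4+2] cycloaddition in which the C8–C7 bond (enol ether terminus to the acrylate β-carbon) leads and the C5–C6 bond follows. The closest known reaction type is the oxazaborolidinium-catalysed enantioselective Diels–Alder reaction of 2-(triisopropylsilyloxy)-1,3-dienes with 2,2,2-trifluoroethyl acrylate. Ring B closes as a suprafacial [4π+2π] six-membered ring closure that joins both diene termini to the two alkene carbons. C5 is set by the catalyst, which exposes one face of the bound acrylate so that the endo-oriented diene bonds through one face only, and the transient C6 centre follows from the endo rule (ester cis to the side chain) and is erased in step 9. The step needs regioselectivity, secured because the 2-silyloxy group and the C5 alkyl group both make C8 the nucleophilic terminus (ester para to the silyloxy group and ortho to the side chain); it needs a reactive s-cis diene, secured by the 2,3-disubstitution and the E geometry that places the side chain outside; and it needs enantiofacial selectivity, which the catalyst must supply because the only stereocentre of the diene (C5') is remote.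

Step 8
Reactants: 14 the trifluoroethyl ester cycloadduct
Product: 15 (1S,2S)-2-[(5R)-5-(tert-butyldimethylsilyloxy)octyl]-3-(2-cyanoethyl)-4-(triisopropylsilyloxy)cyclohex-3-ene-1-carboxylic acid
Conditions: LiOH, THF–H2O (3:1), 0 °C; then 1 M HCl to pH 4
Reagents that add atoms: lithium hydroxide, [Li+].[OH-]
Why: The activated trifluoroethyl ester is saponified under conditions that should leave the nitrile, the hindered silyl enol ether and the silyl ether intact, and the configuration at C6 is irrelevant.

Step 9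
Reactants: 15 the cyclohexenecarboxylic acid
Product: 17 3-[(6S)-6-[(5R)-5-(tert-butyldimethylsilyloxy)octyl]-2-(triisopropylsilyloxy)cyclohex-1-en-1-yl]propanenitrile, via thiohydroxamate ester 16 (not isolated)
Conditions: 1-hydroxypyridine-2(1H)-thione, DCC, DMAP (cat.), CH2Cl2, rt, dark; then t-BuSH, hν (tungsten lamp), 20 °C
Reagents that add atoms: none
Why: Barton reductive decarboxylation, in which the thiohydroxamate ester fragments under light to the secondary C6 radical that abstracts hydrogen from the thiol, removes the activating carbon of the dienophile and leaves C5 untouched.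

Step 10
Reactants: 17 the silyl enol ether nitrile
Product: 18 3-[(6S)-6-[(5R)-5-(tert-butyldimethylsilyloxy)octyl]-2-(triisopropylsilyloxy)cyclohex-1-en-1-yl]propanamide
Conditions: [PtH(PMe2OH)(PMe2O)2H] (2 mol%), EtOH–H2O (4:1), 80 °C
Reagents that add atoms: water, O
Why: Platinum-catalysed hydration of the nitrile under neutral conditions gives the primary amide without cleaving the enol ether or the silyl ether.

Step 11
Reactants: 18 the silyl enol ether amide
Product: 20 (5S)-5-[(5R)-5-(tert-butyldimethylsilyloxy)octyl]-3,4,5,6,7,8-hexahydroquinolin-2(1H)-one, via keto amide 19 (not isolated)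
Conditions: TsOH·H2O (10 mol%), toluene, 80 °C
Reagents that add atoms: none
Why: Acid unmasks the ketone from the silyl enol ether and the primary amide condenses with it (cyclodehydration of a δ-oxo amide) to the preferred tetrasubstituted ene-lactam, so ring A closes and C4a needs no control at this stage.

Step 12
Reactants: 20 the ene-lactam
Product: 21 (4aS,5S,8aR)-5-[(5R)-5-(tert-butyldimethylsilyloxy)octyl]octahydroquinolin-2(1H)-one
Conditions: H2 (5 bar), Pd/C (10%), EtOAc–AcOH (10:1), rt
Reagents that add atoms: none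
Why: Heterogeneous syn-hydrogenation of the tetrasubstituted ene-lactam should deliver both hydrogens to the face opposite the C5 chain (held pseudoaxial by allylic strain with C4), setting C4a and C8a together and giving the cis-fused lactam with H-4a, H-5 and H-8a all cis.

Step 13
Reactants: 21 the cis-fused lactam
Product: 22 tert-butyl (4aS,5S,8aR)-5-[(5R)-5-(tert-butyldimethylsilyloxy)octyl]-2-oxooctahydroquinoline-1(2H)-carboxylate
Conditions: Boc2O, DMAP (cat.), Et3N, MeCN, rt
Reagents that add atoms: di-tert-butyl dicarbonate, CC(C)(C)OC(=O)OC(=O)OC(C)(C)C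
Why: N-Acylation of the lactam activates the ring carbonyl towards organometallic addition and later fixes the conformation of ring A by allylic strain.

Step 14
Reactants: 22 the N-Boc lactam
Product: 23 tert-butyl N-[(1R,2S,3S)-3-[(5R)-5-(tert-butyldimethylsilyloxy)octyl]-2-(3-oxobutyl)cyclohexyl]carbamate
Conditions: MeMgBr (1.2 equiv), THF, −78 °C; H2O
Reagents that add atoms: methylmagnesium bromide, C[Mg]Br
Why: Grignard addition to the imide-like ring carbonyl of an N-Boc lactam gives, after ring opening of the hemiaminal, the methyl ketone that carries the future C2 methyl group.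

Step 15
Reactants: 23 the keto carbamate
Product: 24 tert-butyl (4aS,5S,8aR)-5-[(5R)-5-(tert-butyldimethylsilyloxy)octyl]-2-methyl-4a,5,6,7,8,8a-hexahydroquinoline-1(4H)-carboxylate
Conditions: PPTS (10 mol%), toluene, 4 Å MS, 80 °C
Reagents that add atoms: none
Why: Mild acid-catalysed cyclodehydration of the δ-carbamoyl ketone should give the endocyclic trisubstituted enecarbamate, the more stable regioisomer.

Step 16
Reactants: 24 the 2-methyl enecarbamate
Product: 26 tert-butyl (2R,3R,4aS,5S,8aR)-5-[(5R)-5-(tert-butyldimethylsilyloxy)octyl]-3-hydroxy-2-methyloctahydroquinoline-1(2H)-carboxylate, via epoxide 25 (not isolated)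
Conditions: DMDO, acetone–CH2Cl2, −78 → −40 °C; then Et3SiH, BF3·OEt2, −78 → −40 °C; aq. NaHCO3
Reagents that add atoms: dimethyldioxirane, CC1(C)OO1
Why: Dimethyldioxirane should epoxidise the electron-rich enecarbamate on the convex face of ring A (the face of H-4a and H-8a, since the carbamate holds the C8a–C8 bond axial over the other face), and Lewis-acid opening at C2 followed by axial hydride delivery anti to the C3 oxygen sets C3 and C2 together with methyl and hydroxyl cis (enecarbamate epoxidation with reductive opening of the N,O-acetal epoxide).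

Step 17
Reactants: 26 the N-Boc amino alcohol; 27 (2E)-oct-2-enoic acid
Product: 28 tert-butyl (2R,3R,4aS,5S,8aR)-5-[(5R)-5-(tert-butyldimethylsilyloxy)octyl]-2-methyl-3-[(2E)-oct-2-enoyloxy]octahydroquinoline-1(2H)-carboxylate
Conditions: EDC·HCl, DMAP, CH2Cl2, 0 °C → rt
Reagents that add atoms: none
Why: Steglich esterification acylates only O3 because the nitrogen is blocked as the carbamate and the side-chain hydroxyl as the silyl ether.

Step 18
Reactants: 28 the protected ester
Product: 29 (2R,3R,4aS,5S,8aR)-5-[(5R)-5-hydroxyoctyl]-2-methyldecahydroquinolin-3-yl (2E)-oct-2-enoate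
Conditions: TFA–H2O (9:1), 0 °C → rt; then aq. NaHCO3
Reagents that add atoms: none
Why: Aqueous trifluoroacetic acid removes the tert-butyl carbamate and the silyl ether in one operation while the protonated amine cannot attack the enoate, and neutralisation liberates the target.

**Compound list**
1 | 5-bromopent-1-ene | C=CCCCBr | starting material
2 | (R)-2-propyloxirane | CCC[C@@H]1CO1 | starting material
3 | pent-4-enylmagnesium bromide (not isolated) | C=CCCC[Mg]Br | intermediate
4 | (4R)-dec-9-en-4-ol | C=CCCCC[C@H](O)CCC | intermediate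
5 | tert-butyl[(4R)-dec-9-en-4-yloxy]dimethylsilane | C=CCCCC[C@H](O[Si](C)(C)C(C)(C)C)CCC | intermediate
6 | 3-[(5R)-5-(tert-butyldimethylsilyloxy)octyl]-1,2,4-trioxolane (ozonide, not isolated) | C1OOC(CCCC[C@H](O[Si](C)(C)C(C)(C)C)CCC)O1 | intermediate
7 | (6R)-6-(tert-butyldimethylsilyloxy)nonanal | O=CCCCC[C@H](O[Si](C)(C)C(C)(C)C)CCC | intermediate
8 | dimethyl (2-oxopropyl)phosphonate | CC(=O)CP(=O)(OC)OC | starting material
9 | acrylonitrile | C=CC#N | starting material
10 | dimethyl (5-cyano-2-oxopentan-3-yl)phosphonate (racemic) | CC(=O)C(CCC#N)P(=O)(OC)OC | intermediate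
11 | (4E,10R)-4-acetyl-10-(tert-butyldimethylsilyloxy)tridec-4-enenitrile | CC(=O)/C(CCC#N)=C/CCCC[C@H](O[Si](C)(C)C(C)(C)C)CCC | intermediate
12 | (4E,10R)-10-(tert-butyldimethylsilyloxy)-4-[1-(triisopropylsilyloxy)ethenyl]tridec-4-enenitrile | C=C(O[Si](C(C)C)(C(C)C)C(C)C)/C(CCC#N)=C/CCCC[C@H](O[Si](C)(C)C(C)(C)C)CCC | intermediate
13 | 2,2,2-trifluoroethyl prop-2-enoate | C=CC(=O)OCC(F)(F)F | starting material
14 | 2,2,2-trifluoroethyl (1S,2S)-2-[(5R)-5-(tert-butyldimethylsilyloxy)octyl]-3-(2-cyanoethyl)-4-(triisopropylsilyloxy)cyclohex-3-ene-1-carboxylate | C1(O[Si](C(C)C)(C(C)C)C(C)C)=C(CCC#N)[C@@H](CCCC[C@H](O[Si](C)(C)C(C)(C)C)CCC)[C@@H](C(=O)OCC(F)(F)F)CC1 | intermediate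
15 | (1S,2S)-2-[(5R)-5-(tert-butyldimethylsilyloxy)octyl]-3-(2-cyanoethyl)-4-(triisopropylsilyloxy)cyclohex-3-ene-1-carboxylic acid | C1(O[Si](C(C)C)(C(C)C)C(C)C)=C(CCC#N)[C@@H](CCCC[C@H](O[Si](C)(C)C(C)(C)C)CCC)[C@@H](C(=O)O)CC1 | intermediate
16 | 2-thioxopyridin-1(2H)-yl ester of 15 (not isolated) | C1(O[Si](C(C)C)(C(C)C)C(C)C)=C(CCC#N)[C@@H](CCCC[C@H](O[Si](C)(C)C(C)(C)C)CCC)[C@@H](C(=O)ON2C=CC=CC2=S)CC1 | intermediate
17 | 3-[(6S)-6-[(5R)-5-(tert-butyldimethylsilyloxy)octyl]-2-(triisopropylsilyloxy)cyclohex-1-en-1-yl]propanenitrile | C1(O[Si](C(C)C)(C(C)C)C(C)C)=C(CCC#N)[C@@H](CCCC[C@H](O[Si](C)(C)C(C)(C)C)CCC)CCC1 | intermediate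
18 | 3-[(6S)-6-[(5R)-5-(tert-butyldimethylsilyloxy)octyl]-2-(triisopropylsilyloxy)cyclohex-1-en-1-yl]propanamide | C1(O[Si](C(C)C)(C(C)C)C(C)C)=C(CCC(N)=O)[C@@H](CCCC[C@H](O[Si](C)(C)C(C)(C)C)CCC)CCC1 | intermediate
19 | 3-[(6S)-6-[(5R)-5-(tert-butyldimethylsilyloxy)octyl]-2-oxocyclohexyl]propanamide (both C1 epimers, not isolated) | O=C1C(CCC(N)=O)[C@@H](CCCC[C@H](O[Si](C)(C)C(C)(C)C)CCC)CCC1 | intermediate
20 | (5S)-5-[(5R)-5-(tert-butyldimethylsilyloxy)octyl]-3,4,5,6,7,8-hexahydroquinolin-2(1H)-one | O=C1CCC2=C(CCC[C@@H]2CCCC[C@H](O[Si](C)(C)C(C)(C)C)CCC)N1 | intermediate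
21 | (4aS,5S,8aR)-5-[(5R)-5-(tert-butyldimethylsilyloxy)octyl]octahydroquinolin-2(1H)-one | O=C1CC[C@H]2[C@@H](CCCC[C@H](O[Si](C)(C)C(C)(C)C)CCC)CCC[C@H]2N1 | intermediate
22 | tert-butyl (4aS,5S,8aR)-5-[(5R)-5-(tert-butyldimethylsilyloxy)octyl]-2-oxooctahydroquinoline-1(2H)-carboxylate | O=C1CC[C@H]2[C@@H](CCCC[C@H](O[Si](C)(C)C(C)(C)C)CCC)CCC[C@H]2N1C(=O)OC(C)(C)C | intermediate
23 | tert-butyl N-[(1R,2S,3S)-3-[(5R)-5-(tert-butyldimethylsilyloxy)octyl]-2-(3-oxobutyl)cyclohexyl]carbamate | CC(=O)CC[C@H]1[C@@H](CCCC[C@H](O[Si](C)(C)C(C)(C)C)CCC)CCC[C@H]1NC(=O)OC(C)(C)C | intermediate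
24 | tert-butyl (4aS,5S,8aR)-5-[(5R)-5-(tert-butyldimethylsilyloxy)octyl]-2-methyl-4a,5,6,7,8,8a-hexahydroquinoline-1(4H)-carboxylate | CC1=CC[C@H]2[C@@H](CCCC[C@H](O[Si](C)(C)C(C)(C)C)CCC)CCC[C@H]2N1C(=O)OC(C)(C)C | intermediate
25 | 2,3-epoxide of 24, oxygen on the face of H-4a and H-8a (not isolated) | O1[C@@H]2C[C@H]3[C@@H](CCCC[C@H](O[Si](C)(C)C(C)(C)C)CCC)CCC[C@H]3N(C(=O)OC(C)(C)C)[C@]12C | intermediate
26 | tert-butyl (2R,3R,4aS,5S,8aR)-5-[(5R)-5-(tert-butyldimethylsilyloxy)octyl]-3-hydroxy-2-methyloctahydroquinoline-1(2H)-carboxylate | O[C@@H]1C[C@H]2[C@@H](CCCC[C@H](O[Si](C)(C)C(C)(C)C)CCC)CCC[C@H]2N(C(=O)OC(C)(C)C)[C@@H]1C | intermediate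
27 | (2E)-oct-2-enoic acid | CCCCC/C=C/C(=O)O | starting material
28 | tert-butyl (2R,3R,4aS,5S,8aR)-5-[(5R)-5-(tert-butyldimethylsilyloxy)octyl]-2-methyl-3-[(2E)-oct-2-enoyloxy]octahydroquinoline-1(2H)-carboxylate | CCCCC/C=C/C(=O)O[C@@H]1C[C@H]2[C@@H](CCCC[C@H](O[Si](C)(C)C(C)(C)C)CCC)CCC[C@H]2N(C(=O)OC(C)(C)C)[C@@H]1C | intermediate
29 | (2R,3R,4aS,5S,8aR)-5-[(5R)-5-hydroxyoctyl]-2-methyldecahydroquinolin-3-yl (2E)-oct-2-enoate | CCCCC/C=C/C(=O)O[C@@H]1C[C@H]2[C@@H](CCCC[C@H](O)CCC)CCC[C@H]2N[C@@H]1C | target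

**Step count and risks**
Total steps: 18. Longest linear sequence: 17 (steps 1–3 and 5–18, from 1).

Step 7. What may go wrong: the nitrile may hold back the Lewis acid, the dienol ether may be protonated or may add in an open-chain conjugate fashion without ring closure, and enantiofacial control may erode, so that C5 forms as a mixture. Fallback (auxiliary control in place of catalyst control), setting out from 12: cycloaddition with (R)-4-benzyl-3-(prop-2-enoyl)oxazolidin-2-one promoted by Et2AlCl (1.5 equiv, CH2Cl2, −78 °C) should give the N-acyloxazolidinone cycloadduct F1. The chelated s-cis acryloyl imide is attacked endo on the face remote from the benzyl group, which for the (R)-auxiliary is the face that leads to (5S). LiOH/H2O2 (THF–H2O, 0 °C) then cleaves the auxiliary and the route is rejoined at 15.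

Step 16. What may go wrong: the 2-methyl epoxide may collapse to the 3-ketone by hydride shift, or the hydride may reach C2 with poor facial selectivity. Fallback (the oxygen is introduced by enolate oxidation before the methyl group), setting out from 22: KN(SiMe3)2 (THF, −78 °C) gives the potassium enolate of 22 F2, which 3-phenyl-2-(phenylsulfonyl)oxaziridine should hydroxylate on the convex face to the 3-hydroxy lactam F3. Et3SiOTf/2,6-lutidine gives its triethylsilyl ether F4, and MeMgBr (THF, −78 °C) opens the ring carbonyl to the α-silyloxy methyl ketone F5. Reductive cyclisation with Et3SiH/BF3·OEt2 (CH2Cl2, −78 °C) should give the triethylsilyl ether of 26 F6, and HF·pyridine (THF, 0 °C) removes the triethylsilyl group to rejoin the route at 26.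

Step 12. What may go wrong: the tetrasubstituted ene-lactam may hydrogenate sluggishly, with poor facial selectivity, or only after migration of the double bond towards C8. Fallback (the two ring-fusion centres are set one after the other on the monocycle, before ring A is closed), setting out from 18: Bu4NF/AcOH (THF, −78 °C) should cleave the enol ether with kinetic protonation of C4a anti to the C5 chain to give the cis keto amide F7. NH2OH·HCl/NaOAc (EtOH, rt) gives its oxime F8. Hydrogenation (H2, PtO2, AcOH) should deliver hydrogen to the face opposite the axial C5 chain and give the all-cis amino amide F9, and heating (toluene, 110 °C) closes the lactam with loss of ammonia to rejoin the route at 21.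

**Further compounds**
F1 | step 7 | (4R)-4-benzyl-3-{[(1S,2S)-2-[(5R)-5-(tert-butyldimethylsilyloxy)octyl]-3-(2-cyanoethyl)-4-(triisopropylsilyloxy)cyclohex-3-en-1-yl]carbonyl}oxazolidin-2-one | C1(O[Si](C(C)C)(C(C)C)C(C)C)=C(CCC#N)[C@@H](CCCC[C@H](O[Si](C)(C)C(C)(C)C)CCC)[C@@H](C(=O)N2[C@H](Cc3ccccc3)COC2=O)CC1
F2 | step 16 | potassium enolate of 22 | [K+].[O-]C1=CC[C@H]2[C@@H](CCCC[C@H](O[Si](C)(C)C(C)(C)C)CCC)CCC[C@H]2N1C(=O)OC(C)(C)C
F3 | step 16 | tert-butyl (3R,4aS,5S,8aR)-5-[(5R)-5-(tert-butyldimethylsilyloxy)octyl]-3-hydroxy-2-oxooctahydroquinoline-1(2H)-carboxylate | O[C@@H]1C[C@H]2[C@@H](CCCC[C@H](O[Si](C)(C)C(C)(C)C)CCC)CCC[C@H]2N(C(=O)OC(C)(C)C)C1=O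
F4 | step 16 | tert-butyl (3R,4aS,5S,8aR)-5-[(5R)-5-(tert-butyldimethylsilyloxy)octyl]-2-oxo-3-(triethylsilyloxy)octahydroquinoline-1(2H)-carboxylate | CC[Si](CC)(CC)O[C@@H]1C[C@H]2[C@@H](CCCC[C@H](O[Si](C)(C)C(C)(C)C)CCC)CCC[C@H]2N(C(=O)OC(C)(C)C)C1=O
F5 | step 16 | tert-butyl N-[(1R,2S,3S)-3-[(5R)-5-(tert-butyldimethylsilyloxy)octyl]-2-[(2R)-3-oxo-2-(triethylsilyloxy)butyl]cyclohexyl]carbamate | CC(=O)[C@H](O[Si](CC)(CC)CC)C[C@H]1[C@@H](CCCC[C@H](O[Si](C)(C)C(C)(C)C)CCC)CCC[C@H]1NC(=O)OC(C)(C)C
F6 | step 16 | tert-butyl (2R,3R,4aS,5S,8aR)-5-[(5R)-5-(tert-butyldimethylsilyloxy)octyl]-2-methyl-3-(triethylsilyloxy)octahydroquinoline-1(2H)-carboxylate | CC[Si](CC)(CC)O[C@@H]1C[C@H]2[C@@H](CCCC[C@H](O[Si](C)(C)C(C)(C)C)CCC)CCC[C@H]2N(C(=O)OC(C)(C)C)[C@@H]1C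
F7 | step 12 | 3-[(1S,6S)-6-[(5R)-5-(tert-butyldimethylsilyloxy)octyl]-2-oxocyclohexyl]propanamide | NC(=O)CC[C@H]1[C@@H](CCCC[C@H](O[Si](C)(C)C(C)(C)C)CCC)CCCC1=O
F8 | step 12 | 3-[(1S,6S)-6-[(5R)-5-(tert-butyldimethylsilyloxy)octyl]-2-(hydroxyimino)cyclohexyl]propanamide | NC(=O)CC[C@H]1[C@@H](CCCC[C@H](O[Si](C)(C)C(C)(C)C)CCC)CCCC1=NO
F9 | step 12 | 3-[(1S,2R,6S)-2-amino-6-[(5R)-5-(tert-butyldimethylsilyloxy)octyl]cyclohexyl]propanamide | NC(=O)CC[C@H]1[C@@H](CCCC[C@H](O[Si](C)(C)C(C)(C)C)CCC)CCC[C@H]1N
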